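**Retrosynthetic overview**
1. The last operations are O-desilylation and, before it, closure of ring B. The C3 ester joins dienoic acid 17 (auxiliary-controlled hydroxymethylation, vinylogous HWE) to ring A alcohol 9.
2. Ring B (C5-C6-C7-C8-C9-C10) is closed by the C7–C8 bond. A carbene turns the C7 aldehyde into an acyl anion, and this is acylated by the C8 carbonyl of a spiro β-lactone (temporary ring C10-O-C8-C9). The lactone opens and its oxygen leaves as water.
3. Enabling feature: ring B is a diosphenol, the enol of a C7/C8 1,2-diketone. Both carbons are therefore acyl carbons, 1,6-related on arms at the adjacent ring A atoms C5 and C10. C10 is β to C8, so the later C9=C10 bond can be stored as the lactone C10–O bond, which also activates C8.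
4. Ring A is bought as p-benzoquinone monoketal 1. Asymmetric conjugate methylation sets C4, methylation then allylation sets quaternary C5, and Luche reduction sets C3.
5. Ring order: ring A (from 1), then the temporary β-lactone (step 4), then ring B (step 16).

Key step: step 16

Remark: eremophilane numbering is used (ring A = C1=C2, C3(O-acyl), C4(Me), C5(Me), C10; ring B = C5, C6=C7(OH), C8(=O), C9=C10); the spiro carbon C10 of 5–9, 18 and 19 is drawn for axial attack, but either epimer converges because C10 becomes sp2 in step 16.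

**Route**

Step 1
Reactants: 1 4,4-dimethoxycyclohexa-2,5-dien-1-one
Product: 2 (5R)-4,4-dimethoxy-5-methylcyclohex-2-en-1-one
Conditions: Me2Zn, Cu(OTf)2 (2 mol %), (S)-BINOL-derived phosphoramidite of bis[(R)-1-phenylethyl]amine (4 mol %), toluene, −25 °C; AcOH
Reagents that add atoms: dimethylzinc C[Zn]C
Why: Copper-catalysed asymmetric conjugate addition of a dialkylzinc to a quinone monoketal is a known reaction class; the chiral phosphoramidite selects among the enantiotopic enone faces and sets C4 (ligand enantiomer chosen by analogy with cyclohexenone additions), and the inert zinc enolate should stop a second addition.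

Step 2
Reactants: 2 (5R)-4,4-dimethoxy-5-methylcyclohex-2-en-1-one
Product: 3 (5R,6R)-4,4-dimethoxy-5,6-dimethylcyclohex-2-en-1-one
Conditions: LiN(i-Pr)2, THF, −78 °C; MeI, −78 → 0 °C
Reagents that add atoms: iodomethane CI
Why: Kinetic α'-deprotonation of the enone and SN2 methylation (enolate alkylation) should place the methyl group trans to the C4 methyl group, and this centre is made planar again in step 3, so its configuration is of no consequence.

Step 3
Reactants: 3 (5R,6R)-4,4-dimethoxy-5,6-dimethylcyclohex-2-en-1-one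
Product: 4 (5R,6R)-4,4-dimethoxy-5,6-dimethyl-6-(prop-2-en-1-yl)cyclohex-2-en-1-one
Conditions: LiN(i-Pr)2, THF–DMPU, −78 °C; allyl bromide, −78 → 0 °C
Reagents that add atoms: allyl bromide C=CCBr
Why: In this second enolate alkylation the only acidic site is C5-H, and allyl bromide should attack the trisubstituted enolate anti to the pseudo-axial C4 methyl group, which sets quaternary C5 with the two methyl groups cis.

Step 4
Reactants: 4 (5R,6R)-4,4-dimethoxy-5,6-dimethyl-6-(prop-2-en-1-yl)cyclohex-2-en-1-one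
Product: 6 (4R,8R,9R)-7,7-dimethoxy-8,9-dimethyl-9-(prop-2-en-1-yl)-1-oxaspiro[3.5]non-5-en-2-one, via aldol adduct 5 (not isolated)
Conditions: S-phenyl ethanethioate, LiN(i-Pr)2, THF, −78 °C; 4; −78 → 0 °C; AcOH
Reagents that add atoms: S-phenyl ethanethioate CC(=O)Sc1ccccc1
Why: Aldol addition of a thiol ester lithium enolate to a ketone, followed on warming by 4-exo-trig lactonisation with loss of thiophenolate, is the known one-flask β-lactone synthesis; 1,2-addition is kinetically preferred, C2 is shielded by the ketal, and the enolate should enter axially, away from the axial C5 methyl group (a centre erased in step 16).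

Step 5
Reactants: 6 (4R,8R,9R)-7,7-dimethoxy-8,9-dimethyl-9-(prop-2-en-1-yl)-1-oxaspiro[3.5]non-5-en-2-one
Product: 7 (4R,8R,9R)-8,9-dimethyl-9-(prop-2-en-1-yl)-1-oxaspiro[3.5]non-5-ene-2,7-dione
Conditions: PPTS (cat.), acetone–H2O, 23 °C
Reagents that add atoms: water O
Why: Acid-catalysed hydrolysis of an allylic dimethyl ketal should be far faster than any reaction of the lactone, and C4 should not epimerise because its equatorial methyl epimer is the more stable one (an axial methyl group would be syn-diaxial to C9).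

Step 6
Reactants: 7 (4R,8R,9R)-8,9-dimethyl-9-(prop-2-en-1-yl)-1-oxaspiro[3.5]non-5-ene-2,7-dione
Product: 8 (4R,7S,8R,9R)-7-hydroxy-8,9-dimethyl-9-(prop-2-en-1-yl)-1-oxaspiro[3.5]non-5-en-2-one
Conditions: NaBH4, CeCl3·7H2O, MeOH, −78 °C
Reagents that add atoms: none
Why: In this Luche 1,2-reduction the face of the C3 carbonyl that carries the syn-axial C5 methyl group is blocked, so hydride should arrive from the opposite face and give the pseudo-axial C3 alcohol cis to both methyl groups.

Step 7
Reactants: 8 (4R,7S,8R,9R)-7-hydroxy-8,9-dimethyl-9-(prop-2-en-1-yl)-1-oxaspiro[3.5]non-5-en-2-one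
Product: 9 2-[(4R,7S,8R,9R)-7-hydroxy-8,9-dimethyl-2-oxo-1-oxaspiro[3.5]non-5-en-9-yl]acetaldehyde
Conditions: O3 (1 equiv), CH2Cl2, −78 °C; Me2S
Reagents that add atoms: ozone [O-][O+]=O
Why: In this ozonolysis with reductive work-up the terminal alkene should react first, because the ring alkene is flanked by fully substituted C10 and is deactivated by two allylic C–O bonds.

Step 8
Reactants: 10 (R)-4-benzyl-1,3-oxazolidin-2-one
Product: 11 (R)-4-benzyl-3-butanoyl-1,3-oxazolidin-2-one
Conditions: n-BuLi, THF, −78 °C; butanoyl chloride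
Reagents that add atoms: butanoyl chloride CCCC(=O)Cl
Why: N-Acylation of the lithiated oxazolidinone with an acid chloride is a standard way to attach the chiral auxiliary.

Step 9
Reactants: 11 (R)-4-benzyl-3-butanoyl-1,3-oxazolidin-2-one
Product: 12 (R)-4-benzyl-3-[(S)-2-(hydroxymethyl)butanoyl]-1,3-oxazolidin-2-one
Conditions: TiCl4, i-Pr2NEt, CH2Cl2, 0 °C; 1,3,5-trioxane, TiCl4, 0 °C; H2O
Reagents that add atoms: 1,3,5-trioxane C1OCOCO1
Why: In this auxiliary-controlled aldol-type hydroxymethylation the chelated (Z)-titanium enolate meets formaldehyde (released from trioxane) on the face away from the benzyl group, which sets the side-chain stereocentre.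

Step 10
Reactants: 12 (R)-4-benzyl-3-[(S)-2-(hydroxymethyl)butanoyl]-1,3-oxazolidin-2-one
Product: 13 (R)-4-benzyl-3-[(S)-2-{[(tert-butyldimethylsilyl)oxy]methyl}butanoyl]-1,3-oxazolidin-2-one
Conditions: TBSCl, imidazole, DMF, 23 °C
Reagents that add atoms: tert-butyldimethylsilyl chloride CC(C)(C)[Si](C)(C)Cl
Why: Silylation of the primary alcohol is routine and prevents retro-aldol loss and lactonisation in the next steps.

Step 11
Reactants: 13 (R)-4-benzyl-3-[(S)-2-{[(tert-butyldimethylsilyl)oxy]methyl}butanoyl]-1,3-oxazolidin-2-one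
Product: 14 (R)-2-{[(tert-butyldimethylsilyl)oxy]methyl}butan-1-ol
Conditions: LiBH4, H2O (1 equiv), Et2O, 0 °C
Reagents that add atoms: none
Why: Reductive cleavage of the N-acyl oxazolidinone with LiBH4 attacks the exocyclic carbonyl, leaves the stereocentre untouched and returns the auxiliary.

Step 12
Reactants: 14 (R)-2-{[(tert-butyldimethylsilyl)oxy]methyl}butan-1-ol
Product: 15 (S)-2-{[(tert-butyldimethylsilyl)oxy]methyl}butanal
Conditions: Dess–Martin periodinane, CH2Cl2, 0 → 23 °C
Reagents that add atoms: none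
Why: Dess–Martin oxidation is mild and non-basic, so the α-stereocentre of the aldehyde should be kept.

Step 13
Reactants: 15 (S)-2-{[(tert-butyldimethylsilyl)oxy]methyl}butanal
Product: 16 ethyl (2E,4E,6R)-6-{[(tert-butyldimethylsilyl)oxy]methyl}octa-2,4-dienoate
Conditions: triethyl 4-phosphonocrotonate, LiN(SiMe3)2, THF, −78 → 0 °C
Reagents that add atoms: triethyl (E)-4-phosphonocrotonate CCOC(=O)/C=C/CP(=O)(OCC)OCC
Why: The vinylogous Horner–Wadsworth–Emmons olefination of an aldehyde with the stabilised phosphonate anion should give the (2E,4E)-dienoate, and the low temperature limits epimerisation of the aldehyde.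

Step 14
Reactants: 16 ethyl (2E,4E,6R)-6-{[(tert-butyldimethylsilyl)oxy]methyl}octa-2,4-dienoate
Product: 17 (2E,4E,6R)-6-{[(tert-butyldimethylsilyl)oxy]methyl}octa-2,4-dienoic acid
Conditions: LiOH, THF–MeOH–H2O, 23 °C; 1 M HCl to pH 4
Reagents that add atoms: lithium hydroxide [Li+].[OH-]
Why: Saponification of the ethyl ester leaves the silyl ether and the diene geometry unchanged.

Step 15
Reactants: 9 2-[(4R,7S,8R,9R)-7-hydroxy-8,9-dimethyl-2-oxo-1-oxaspiro[3.5]non-5-en-9-yl]acetaldehyde; 17 (2E,4E,6R)-6-{[(tert-butyldimethylsilyl)oxy]methyl}octa-2,4-dienoic acid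
Product: 18 (4R,7S,8R,9R)-8,9-dimethyl-2-oxo-9-(2-oxoethyl)-1-oxaspiro[3.5]non-5-en-7-yl (2E,4E,6R)-6-{[(tert-butyldimethylsilyl)oxy]methyl}octa-2,4-dienoate
Conditions: DCC, DMAP, CH2Cl2, 0 → 23 °C
Reagents that add atoms: none
Why: Steglich esterification acylates the only hydroxyl group with retention at C3, and the aldehyde and the hindered β-lactone should tolerate the neutral conditions.

Step 16
Reactants: 18 (4R,7S,8R,9R)-8,9-dimethyl-2-oxo-9-(2-oxoethyl)-1-oxaspiro[3.5]non-5-en-7-yl (2E,4E,6R)-6-{[(tert-butyldimethylsilyl)oxy]methyl}octa-2,4-dienoate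
Product: 20 (1R,2S,8aS)-7-hydroxy-1,8a-dimethyl-6-oxo-1,2,6,8a-tetrahydronaphthalen-2-yl (2E,4E,6R)-6-{[(tert-butyldimethylsilyl)oxy]methyl}octa-2,4-dienoate, via hydroxy-diketone 19 (not isolated)
Conditions: 2-(perfluorophenyl)-6,7-dihydro-5H-pyrrolo[2,1-c][1,2,4]triazol-2-ium tetrafluoroborate (20 mol %), DBU (1.2 equiv), 4 Å molecular sieves, THF (0.01 M), 23 → 40 °C; AcOH
Reagents that add atoms: none
Why: Proposed new method: the triazolylidene adds to the only aldehyde (C7) and a proton shift gives the acyl-anion equivalent (Breslow intermediate), whose nucleophilic C7 attacks the strained lactone carbonyl C8, after which the tetrahedral intermediate collapses by opening the four-membered ring and the carbene is expelled to give hydroxy-diketone 19. DBU then removes the C10 hydroxyl group by E1cB (C9=C10, conjugated with C1=C2) and the C7 ketone enolises towards C6, so the diosphenol of ring B appears at its final oxidation level with water as the only by-product. The closest known reaction types are the carbene-catalysed intramolecular crossed benzoin reaction of aldehydes with ketones and the carbene-initiated acyl-oxygen opening of β-lactones; acylation of the acyl-anion equivalent by a lactone is the new element, and ring strain is what should make an ester-level carbonyl electrophilic enough and the addition irreversible. Ring B closes in a 6-exo-trig mode (C7 onto C8, the two arms held gauche on the adjacent atoms C5 and C10 and compressed by quaternary C5), while the temporary oxetanone ring is cleaved in the same event. No new stereocentre survives (C7, C8, C9 and C10 all end sp2 and the C10 centre of 18 is erased), and C3, C4, C5 and the side-chain centre are not touched. The chemoselectivity is secured by the substrate: the aldehyde is the only group that can become an acyl anion, the two ordinary esters are far less electrophilic than the β-lactone, C8 is the only carbonyl within reach of C7, and high dilution suppresses intermolecular benzoin coupling.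

Step 17
Reactants: 20 (1R,2S,8aS)-7-hydroxy-1,8a-dimethyl-6-oxo-1,2,6,8a-tetrahydronaphthalen-2-yl (2E,4E,6R)-6-{[(tert-butyldimethylsilyl)oxy]methyl}octa-2,4-dienoate
Product: 21 septeremophilane E, (1R,2S,8aS)-7-hydroxy-1,8a-dimethyl-6-oxo-1,2,6,8a-tetrahydronaphthalen-2-yl (2E,4E,6R)-6-(hydroxymethyl)octa-2,4-dienoate
Conditions: HF·pyridine, THF, 0 → 23 °C
Reagents that add atoms: none
Why: Fluoride-mediated desilylation of the primary silyl ether under buffered acidic conditions should spare the ester, the trienone and the diosphenol.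

**Compound list**
1 | 4,4-dimethoxycyclohexa-2,5-dien-1-one | COC1(OC)C=CC(=O)C=C1 | starting material
2 | (5R)-4,4-dimethoxy-5-methylcyclohex-2-en-1-one | COC1(OC)C=CC(=O)C[C@H]1C | intermediate
3 | (5R,6R)-4,4-dimethoxy-5,6-dimethylcyclohex-2-en-1-one | COC1(OC)C=CC(=O)[C@H](C)[C@H]1C | intermediate
4 | (5R,6R)-4,4-dimethoxy-5,6-dimethyl-6-(prop-2-en-1-yl)cyclohex-2-en-1-one | COC1(OC)C=CC(=O)[C@@](CC=C)(C)[C@H]1C | intermediate
5 | S-phenyl 2-[(1R,5R,6R)-1-hydroxy-4,4-dimethoxy-5,6-dimethyl-6-(prop-2-en-1-yl)cyclohex-2-en-1-yl]ethanethioate (formed as its lithium alkoxide) | COC1(OC)C=C[C@](O)(CC(=O)Sc2ccccc2)[C@@](CC=C)(C)[C@H]1C | intermediate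
6 | (4R,8R,9R)-7,7-dimethoxy-8,9-dimethyl-9-(prop-2-en-1-yl)-1-oxaspiro[3.5]non-5-en-2-one | COC1(OC)C=C[C@]2(CC(=O)O2)[C@@](CC=C)(C)[C@H]1C | intermediate
7 | (4R,8R,9R)-8,9-dimethyl-9-(prop-2-en-1-yl)-1-oxaspiro[3.5]non-5-ene-2,7-dione | O=C1C=C[C@]2(CC(=O)O2)[C@@](CC=C)(C)[C@H]1C | intermediate
8 | (4R,7S,8R,9R)-7-hydroxy-8,9-dimethyl-9-(prop-2-en-1-yl)-1-oxaspiro[3.5]non-5-en-2-one | O[C@H]1C=C[C@]2(CC(=O)O2)[C@@](CC=C)(C)[C@H]1C | intermediate
9 | 2-[(4R,7S,8R,9R)-7-hydroxy-8,9-dimethyl-2-oxo-1-oxaspiro[3.5]non-5-en-9-yl]acetaldehyde | O[C@H]1C=C[C@]2(CC(=O)O2)[C@@](CC=O)(C)[C@H]1C | intermediate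
10 | (R)-4-benzyl-1,3-oxazolidin-2-one | O=C1N[C@H](Cc2ccccc2)CO1 | starting material
11 | (R)-4-benzyl-3-butanoyl-1,3-oxazolidin-2-one | CCCC(=O)N1[C@H](Cc2ccccc2)COC1=O | intermediate
12 | (R)-4-benzyl-3-[(S)-2-(hydroxymethyl)butanoyl]-1,3-oxazolidin-2-one | CC[C@H](C(=O)N1[C@H](Cc2ccccc2)COC1=O)CO | intermediate
13 | (R)-4-benzyl-3-[(S)-2-{[(tert-butyldimethylsilyl)oxy]methyl}butanoyl]-1,3-oxazolidin-2-one | CC[C@H](C(=O)N1[C@H](Cc2ccccc2)COC1=O)CO[Si](C)(C)C(C)(C)C | intermediate
14 | (R)-2-{[(tert-butyldimethylsilyl)oxy]methyl}butan-1-ol | CC[C@H](CO)CO[Si](C)(C)C(C)(C)C | intermediate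
15 | (S)-2-{[(tert-butyldimethylsilyl)oxy]methyl}butanal | CC[C@H](C=O)CO[Si](C)(C)C(C)(C)C | intermediate
16 | ethyl (2E,4E,6R)-6-{[(tert-butyldimethylsilyl)oxy]methyl}octa-2,4-dienoate | CC[C@H](/C=C/C=C/C(=O)OCC)CO[Si](C)(C)C(C)(C)C | intermediate
17 | (2E,4E,6R)-6-{[(tert-butyldimethylsilyl)oxy]methyl}octa-2,4-dienoic acid | CC[C@H](/C=C/C=C/C(=O)O)CO[Si](C)(C)C(C)(C)C | intermediate
18 | (4R,7S,8R,9R)-8,9-dimethyl-2-oxo-9-(2-oxoethyl)-1-oxaspiro[3.5]non-5-en-7-yl (2E,4E,6R)-6-{[(tert-butyldimethylsilyl)oxy]methyl}octa-2,4-dienoate | CC[C@H](/C=C/C=C/C(=O)O[C@H]1C=C[C@]2(CC(=O)O2)[C@@](CC=O)(C)[C@H]1C)CO[Si](C)(C)C(C)(C)C | intermediate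
19 | (1R,2S,4aR,8aR)-4a-hydroxy-1,8a-dimethyl-6,7-dioxo-1,2,4a,5,6,7,8,8a-octahydronaphthalen-2-yl (2E,4E,6R)-6-{[(tert-butyldimethylsilyl)oxy]methyl}octa-2,4-dienoate | CC[C@H](/C=C/C=C/C(=O)O[C@H]1C=C[C@]2(O)CC(=O)C(=O)C[C@]2(C)[C@H]1C)CO[Si](C)(C)C(C)(C)C | intermediate
20 | (1R,2S,8aS)-7-hydroxy-1,8a-dimethyl-6-oxo-1,2,6,8a-tetrahydronaphthalen-2-yl (2E,4E,6R)-6-{[(tert-butyldimethylsilyl)oxy]methyl}octa-2,4-dienoate | CC[C@H](/C=C/C=C/C(=O)O[C@H]1C=CC2=CC(=O)C(O)=C[C@]2(C)[C@H]1C)CO[Si](C)(C)C(C)(C)C | intermediate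
21 | septeremophilane E | CC[C@H](/C=C/C=C/C(=O)O[C@H]1C=CC2=CC(=O)C(O)=C[C@]2(C)[C@H]1C)CO | target

**Step count**
Total step count: 17. Longest linear sequence: 10 steps (steps 1–7 and 15–17).

**Steps most likely to fail**

Step 16 (key step)
- What may go wrong: the carbene or DBU may consume the β-lactone before the C–C bond forms, either by acyl-oxygen opening or by E1cB opening to the dienoate carboxylate. Acylation of the acyl-anion equivalent may also be slower than intermolecular benzoin coupling.
- The fallback uses known chemistry, makes the same C7–C8 bond first as an olefin, sets out from 4 and returns at 20.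
- CH2=CHCH2MgBr adds 1,2 to ketone 4 to give diallyl carbinol F1.
- Ring-closing metathesis with the second-generation Grubbs catalyst joins C7 and C8 and gives octalin ketal F2.
- PPTS in wet acetone frees hydroxy enone F3, and Luche reduction gives diol F4.
- Steglich esterification of the secondary hydroxyl group with 17 gives ester F5.
- OsO4 (cat.) with NMO dihydroxylates the unhindered, electron-rich C7=C8 bond to give triol F6.
- Swern oxidation of both secondary alcohols followed by DBU passes through 19 and gives 20.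

Step 4
- What may go wrong: the hindered ketone may enolise or the aldolate may revert before it lactonises, and the tertiary allylic β-lactone may ionise or lose CO2 on work-up.
- The fallback replaces the one-flask process by a stepwise build-up, sets out from 4 and returns at 6.
- A Reformatsky reaction (Zn, BrCH2CO2Et, THF) gives hydroxy ester F7 under almost non-basic conditions.
- LiOH at 0 °C gives hydroxy acid F8.
- Cyclodehydration with PhSO2Cl in pyridine at 0 °C activates the carboxyl group and closes the β-lactone 6.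

Step 6
- What may go wrong: facial selectivity of the hydride delivery at C3 may be poor.
- The fallback makes both epimers useful, sets out from 7 and returns at 18.
- The unwanted product, C3-epimeric alcohol F9, is separated.
- Ozonolysis as in step 7 converts it to epimeric aldehyde F10.
- A Mitsunobu reaction (PPh3, DIAD) couples F10 with acid 17. This inverts C3 and installs the ester in one operation to give 18, with competing SN2' attack as the process to watch.

**Further compounds**
F1 | step 16 | (1R,5R,6R)-4,4-dimethoxy-5,6-dimethyl-1,6-di(prop-2-en-1-yl)cyclohex-2-en-1-ol | COC1(OC)C=C[C@](O)(CC=C)[C@@](CC=C)(C)[C@H]1C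
F2 | step 16 | octalin ketal (C10 hydroxyl, C3 dimethyl ketal, C1=C2 and C7=C8 double bonds) | COC1(OC)C=C[C@]2(O)CC=CC[C@]2(C)[C@H]1C
F3 | step 16 | hydroxy enone (C3 ketone, C10 hydroxyl, C7=C8 double bond) | O=C1C=C[C@]2(O)CC=CC[C@]2(C)[C@H]1C
F4 | step 16 | diol (C3 and C10 hydroxyl groups, C7=C8 double bond) | O[C@H]1C=C[C@]2(O)CC=CC[C@]2(C)[C@H]1C
F5 | step 16 | C3 ester of F4 with acid 17 | CC[C@H](/C=C/C=C/C(=O)O[C@H]1C=C[C@]2(O)CC=CC[C@]2(C)[C@H]1C)CO[Si](C)(C)C(C)(C)C
F6 | step 16 | C7,C8-cis-diol of F5 (configuration at C7 and C8 of no consequence, both are oxidised) | CC[C@H](/C=C/C=C/C(=O)O[C@H]1C=C[C@]2(O)CC(O)C(O)C[C@]2(C)[C@H]1C)CO[Si](C)(C)C(C)(C)C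
F7 | step 4 | ethyl 2-[(1R,5R,6R)-1-hydroxy-4,4-dimethoxy-5,6-dimethyl-6-(prop-2-en-1-yl)cyclohex-2-en-1-yl]acetate | COC1(OC)C=C[C@](O)(CC(=O)OCC)[C@@](CC=C)(C)[C@H]1C
F8 | step 4 | 2-[(1R,5R,6R)-1-hydroxy-4,4-dimethoxy-5,6-dimethyl-6-(prop-2-en-1-yl)cyclohex-2-en-1-yl]acetic acid | COC1(OC)C=C[C@](O)(CC(=O)O)[C@@](CC=C)(C)[C@H]1C
F9 | step 6 | (4R,7R,8R,9R)-7-hydroxy-8,9-dimethyl-9-(prop-2-en-1-yl)-1-oxaspiro[3.5]non-5-en-2-one | O[C@@H]1C=C[C@]2(CC(=O)O2)[C@@](CC=C)(C)[C@H]1C
F10 | step 6 | 2-[(4R,7R,8R,9R)-7-hydroxy-8,9-dimethyl-2-oxo-1-oxaspiro[3.5]non-5-en-9-yl]acetaldehyde | O[C@@H]1C=C[C@]2(CC(=O)O2)[C@@](CC=O)(C)[C@H]1C
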